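**Retrosynthetic overview** (ent-kaurane numbering, C1–C20, is used for all compounds)
1. Enabling feature: quaternary C8 is the α-carbon of the C7 lactone carbonyl and of the C15 carbinol and carries C14H2, and the δ-lactone (O–C7–C8–C9–C10–C20) and carbocycle C (C8–C9–C11–C12–C13–C14) share the bond C8–C9. C7/C8/C14/C15/C16 is therefore a 2-methylene-3-oxobutanoate on O-20, and C9/C11/C12/C13 a butadienyl group on C10.
2. Key disconnection: ester-tethered intramolecular Diels–Alder reaction (C8–C9 and C13–C14) that closes the lactone and ring C together; the dienophile is unveiled in the flask by oxidation of a Morita–Baylis–Hillman carbinol.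
3. Ring D last: a temporary C13–SiMe3 bond (from a 1-silyl diene) is cleaved by protodesilylation, which moves the ring C alkene to C12=C13; palladium-mediated cycloalkenylation of the C15 enol silane then forms C16–C13. C17 comes from a Mannich methylenation, the C15 alcohol from a Luche reduction.
4. Ring A: from 4,4-dimethylcyclohexanone; C5 by auxiliary-controlled conjugate formylation of the 2-carbomethoxy enone, C10 by trans ethynylation of the β-keto ester, C1 by hydride reduction, the diene by hydrozirconation and Negishi coupling.
5. Order of ring formation: A (starting material) → lactone + C (step 12) → D (step 14).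

Key step: step 12

Remark: the sense of induction of the (S)-auxiliary in step 4 is assumed by analogy with its additions to alkylidene malonates; if it proves opposite, the (R)-hydrazone (from RAMP) is used and nothing else changes.

Step 1
Reactants: 1 4,4-dimethylcyclohexan-1-one
Product: 2 methyl 5,5-dimethyl-2-oxocyclohexane-1-carboxylate
Conditions: NaH, (MeO)2CO, THF, reflux; AcOH quench
Reagents that add atoms: dimethyl carbonate, COC(=O)OC
Why: Claisen-type C-acylation of the symmetrical ketone enolate, driven by formation of the β-keto ester enolate; no stereocentre is involved.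

Step 2
Reactants: 2 methyl 5,5-dimethyl-2-oxocyclohexane-1-carboxylate
Product: 5 methyl 3,3-dimethyl-6-oxocyclohex-1-ene-1-carboxylate, via selenide 3 (not isolated), via selenoxide 4 (not isolated)
Conditions: PhSeCl, pyridine, CH2Cl2, 0 °C; then 30% H2O2, 0 °C to rt
Reagents that add atoms: none
Why: α-selenenylation of the β-keto ester and selenoxide syn-elimination, which can only run towards the ring CH2 (future C5), should give the doubly activated enone.

Step 3
Reactants: 6 (S)-1-amino-2-(methoxymethyl)pyrrolidine (SAMP)
Product: 7 formaldehyde SAMP-hydrazone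
Conditions: (CH2O)n, MgSO4, CH2Cl2, rt
Reagents that add atoms: formaldehyde (as paraformaldehyde), C=O
Why: simple hydrazone condensation; the auxiliary stereocentre is untouched.

Step 4
Reactants: 5 methyl 3,3-dimethyl-6-oxocyclohex-1-ene-1-carboxylate; 7 formaldehyde SAMP-hydrazone
Product: 8 methyl 6-[(E)-{[(2S)-2-(methoxymethyl)pyrrolidin-1-yl]imino}methyl]-5,5-dimethyl-2-oxocyclohexane-1-carboxylate (C5 as in the target; C10 epimers and enol)
Conditions: MgI2 (20 mol%), CH2Cl2, −78 to 0 °C
Reagents that add atoms: none
Why: conjugate addition of the aza-enamine carbon of the formaldehyde hydrazone (a neutral formyl anion equivalent) to the chelated alkylidene β-keto ester, a reaction type known for alkylidene malonates and enones; the pyrrolidine auxiliary differentiates the two faces of C5 and sets this first stereocentre.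

Step 5
Reactants: 8 hydrazone keto ester
Product: 10 methyl 6-(1,3-dioxolan-2-yl)-5,5-dimethyl-2-oxocyclohexane-1-carboxylate (C5 as in the target), via keto aldehyde 9 (not isolated)
Conditions: sat. aq. oxalic acid, Et2O, rt; then (TMSOCH2)2, TMSOTf (cat.), CH2Cl2, −78 °C
Reagents that add atoms: 1,2-bis(trimethylsilyloxy)ethane, C[Si](C)(C)OCCO[Si](C)(C)C
Why: mild hydrolytic hydrazone cleavage (auxiliary recovered) followed at once by aldehyde-selective dioxolane formation under silyl triflate catalysis, so that the C5 stereocentre next to the free aldehyde has little time to enolise.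

Step 6
Reactants: 10 dioxolanyl β-keto ester
Product: 11 methyl 6-(1,3-dioxolan-2-yl)-1-ethynyl-5,5-dimethyl-2-oxocyclohexane-1-carboxylate (ethynyl trans to the dioxolanyl group)
Conditions: TMS-EBX, TBAF, THF, −78 °C to rt
Reagents that add atoms: TMS-EBX (1-[(trimethylsilyl)ethynyl]-1,2-benziodoxol-3(1H)-one), C[Si](C)(C)C#CI1OC(=O)c2ccccc12
Why: electrophilic α-ethynylation of the β-keto ester enolate by the ethynylbenziodoxolone formed in the flask; the enolate should be attacked anti to the pseudo-axial C5 substituent, which places the ethynyl group (C9, C11) trans to C6 and the ester (future C20) cis, and fixes quaternary C10.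

Step 7
Reactants: 11 ethynyl keto ester
Product: 12 3-(1,3-dioxolan-2-yl)-2-ethynyl-2-(hydroxymethyl)-4,4-dimethylcyclohexan-1-ol (C1 OH, C20 and C6 on one face, ethynyl on the other)
Conditions: LiAlH4, THF, −78 to 0 °C
Reagents that add atoms: none
Why: hydride reduction of ketone and ester; hydride should reach C1 from the face of the slim ethynyl group, away from the ester and the C5 substituent, giving the C1 alcohol cis to C20 as in the target.

Step 8
Reactants: 12 ethynyl diol
Product: 13 3-(1,3-dioxolan-2-yl)-2-(hydroxymethyl)-4,4-dimethyl-2-[(1E,3E)-4-(trimethylsilyl)buta-1,3-dien-1-yl]cyclohexan-1-ol (ring stereocentres as in 12)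
Conditions: Cp2Zr(H)Cl (3.5 equiv), THF, rt; then ZnCl2, Pd(PPh3)4 (5 mol%), (E)-BrCH=CHSiMe3, rt
Reagents that add atoms: (E)-(2-bromovinyl)trimethylsilane, Br/C=C/[Si](C)(C)C
Why: syn hydrozirconation puts zirconium on the terminal alkyne carbon and Negishi coupling after transmetalation to zinc proceeds with retention in both partners, giving the (1E,3E)-silyl diene; the free hydroxyls are only converted into zirconium alkoxides by the excess reagent.

Step 9
Reactants: 13 silyl dienyl diol
Product: 14 C20 acrylate of 13 (C1 OH free)
Conditions: CH2=CHCOCl, Et3N, CH2Cl2, −78 °C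
Reagents that add atoms: acryloyl chloride, C=CC(=O)Cl
Why: acylation at low temperature should take the primary neopentyl alcohol in preference to the more hindered secondary C1 alcohol.

Step 10
Reactants: 14 C20 acrylate
Product: 15 C1 acetate, C20 acrylate
Conditions: Ac2O, DMAP (cat.), pyridine, rt
Reagents that add atoms: acetic anhydride, CC(=O)OC(C)=O
Why: DMAP-catalysed acetylation installs the C1 acetate of the target early; it is also the small substituent wanted on C1 in the key step.

Step 11
Reactants: 15 acetate acrylate
Product: 16 C20 2-(1-hydroxyethyl)acrylate (both carbinol epimers)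
Conditions: MeCHO, DABCO, 1,4-dioxane/H2O, rt
Reagents that add atoms: acetaldehyde, CC=O
Why: Morita–Baylis–Hillman reaction of the acrylate with acetaldehyde attaches C15 and C16 to C8; the carbinol configuration is irrelevant because it is oxidised in the next step.

Step 12
Reactants: 16 Morita–Baylis–Hillman carbinol
Product: 18 Diels–Alder adduct: δ-lactone (spiro to ring A at C10) cis-fused to cyclohex-11-ene C, C8 acetyl syn to H9, C13 SiMe3 anti to the acetyl, via methylene keto ester 17 (not isolated)
Conditions: Dess–Martin periodinane, pyridine, CH2Cl2, 0 °C to rt; then PhMe (0.005 M), 60 °C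
Reagents that add atoms: none
Why: Dess–Martin oxidation of the carbinol unveils the 2-methylene-3-oxobutanoate 17, a doubly activated 1,1-disubstituted dienophile held by the O-20 ester four atoms from diene carbon C9, which should undergo a normal-demand intramolecular Diels–Alder reaction (closest known types: ester-tethered 1,7,9-decatriene cycloadditions and Diels–Alder trapping of α-methylene β-keto esters made by oxidation of Baylis–Hillman adducts). The transition state should be asynchronous, C14 bonding first to the silyl-bearing terminus C13 (ipso attack, β-silyl stabilised) so that the congested C8–C9 bond closes late; this one event closes the δ-lactone (type 1 mode, six-membered, through C8–C9) and cyclohexene C (through C8–C9 and C13–C14) and creates quaternary C8. C9 against C10: the allylic quaternary C10 should hold its tether arm C20 over the dienophile, its smaller ring branch C1 (CH–OAc) eclipsed with the diene and its bulkier branch C5 (dioxolanyl, next to CMe2) anti, which exposes the diene face that leads to the C9 configuration of the target. C8: the lactone carbonyl should take the endo position (cis-fused lactone) because in the trans-fused alternative the acetyl group would be gauche to both C10 and C11, and the E geometry of C9=C11 then puts H9 syn to the acetyl carbon C15 (the E-silyl group ends up anti to C15 and is removed in step 13). The selectivities needed are the π-face of the diene and cis ring fusion (argued above), regiochemistry (fixed by the tether and electronically matched) and cyclisation ahead of hetero-Diels–Alder dimerisation of 17 (high dilution).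

Step 13
Reactants: 18 Diels–Alder adduct
Product: 19 desilylated lactone with the ring C alkene at C12=C13 (C8 acetyl, C11H2)
Conditions: TFA, CH2Cl2, 0 °C
Reagents that add atoms: none
Why: acid-induced SE2′ protodesilylation of the allylsilane: protonation at C11 gives the β-silyl cation and loss of silicon leaves the C12=C13 alkene, a position the cycloaddition cannot deliver directly; no stereocentre is created and the cyclic acetal should survive anhydrous acid at low temperature.

Step 14
Reactants: 19 methyl ketone with C12=C13
Product: 21 tetracyclic 17-nor-15-ketone with C11=C12 (ring D closed, C16H2), via enol silane 20 (not isolated)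
Conditions: LiHMDS, TMSCl, THF, −78 °C; then Pd(OAc)2 (1.1 equiv), MeCN, rt
Reagents that add atoms: none
Why: the methyl ketone can enolise only towards C16 (C8 is quaternary), and oxidative cycloalkenylation of the enol silane by divalent palladium (Saegusa–Ito-type palladium enolate, syn carbopalladation of C12=C13, syn β-hydride elimination towards C11) should close ring D through C16–C13, a known route to bicyclo[3.2.1]octanones; C13 is set by the bridge, since the axial C15 arm reaches only one face.

Step 15
Reactants: 21 unsaturated tetracyclic ketone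
Product: 22 saturated 17-nor-15-ketone
Conditions: H2 (1 atm), Pd/C, EtOAc, rt
Reagents that add atoms: none
Why: heterogeneous hydrogenation of the only alkene (C11=C12); no new stereocentre.

Step 16
Reactants: 22 saturated 15-ketone
Product: 25 15-oxo-16-methylene enone (dioxolane, C1 acetate), via Mannich base 23 (not isolated), via methiodide 24 (not isolated)
Conditions: LiHMDS, THF, −78 °C; Me2N=CH2 I, −78 to 0 °C; MeI, CH2Cl2, rt; aq. NaHCO3
Reagents that add atoms: Eschenmoser's salt (N,N-dimethylmethyleneiminium iodide), C=[N+](C)C.[I-]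
Why: the ketone enolises only towards C16; Mannich reaction with Eschenmoser's salt, quaternisation and E1cB elimination install the exocyclic C16=C17 enone.

Step 17
Reactants: 25 enone
Product: 26 C15 allylic alcohol (C15 as in the target), dioxolane
Conditions: NaBH4, CeCl3·7H2O, MeOH, −78 °C
Reagents that add atoms: none
Why: Luche 1,2-reduction; hydride should attack C15 from the face of the one-carbon bridge C14 (exo face of the bicyclo[3.2.1]octanone), which places the hydroxyl on the side of C9 as in the target, while lactone, acetate and acetal are untouched.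

Step 18
Reactants: 26 allylic alcohol acetal
Product: 27 target CNP0117386.1
Conditions: TsOH·H2O (cat.), acetone/H2O, 40 °C
Reagents that add atoms: water, O
Why: acid-catalysed hydrolysis of the dioxolane frees the C6 aldehyde, which stays equatorial at C5; lactone, acetate and the allylic alcohol next to quaternary C8 should tolerate the mild acid.

**Compound list**
1 | 4,4-dimethylcyclohexan-1-one | CC1(C)CCC(=O)CC1 | starting material
2 | methyl 5,5-dimethyl-2-oxocyclohexane-1-carboxylate | COC(=O)C1CC(C)(C)CCC1=O | intermediate
3 | methyl 5,5-dimethyl-2-oxo-1-(phenylselanyl)cyclohexane-1-carboxylate | COC(=O)C1([Se]c2ccccc2)CC(C)(C)CCC1=O | intermediate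
4 | selenoxide of 3 | COC(=O)C1([Se](=O)c2ccccc2)CC(C)(C)CCC1=O | intermediate
5 | methyl 3,3-dimethyl-6-oxocyclohex-1-ene-1-carboxylate | COC(=O)C1=CC(C)(C)CCC1=O | intermediate
6 | (S)-1-amino-2-(methoxymethyl)pyrrolidine (SAMP) | COC[C@@H]1CCCN1N | starting material
7 | formaldehyde SAMP-hydrazone | COC[C@@H]1CCCN1N=C | intermediate
8 | hydrazone keto ester (C5 set; C10 epimers) | COC(=O)C1C(=O)CCC(C)(C)[C@H]1/C=N/N1CCC[C@H]1COC | intermediate
9 | methyl 6-formyl-5,5-dimethyl-2-oxocyclohexane-1-carboxylate | COC(=O)C1C(=O)CCC(C)(C)[C@H]1C=O | intermediate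
10 | methyl 6-(1,3-dioxolan-2-yl)-5,5-dimethyl-2-oxocyclohexane-1-carboxylate | COC(=O)C1C(=O)CCC(C)(C)[C@H]1C1OCCO1 | intermediate
11 | methyl 6-(1,3-dioxolan-2-yl)-1-ethynyl-5,5-dimethyl-2-oxocyclohexane-1-carboxylate (ethynyl trans to dioxolanyl) | COC(=O)[C@@]1(C#C)C(=O)CCC(C)(C)[C@H]1C1OCCO1 | intermediate
12 | ethynyl diol (C1 OH, C20, C6 cis) | OC[C@@]1(C#C)[C@@H](O)CCC(C)(C)[C@H]1C1OCCO1 | intermediate
13 | (1E,3E)-4-(trimethylsilyl)butadienyl diol | OC[C@@]1(/C=C/C=C/[Si](C)(C)C)[C@@H](O)CCC(C)(C)[C@H]1C1OCCO1 | intermediate
14 | C20 acrylate | C=CC(=O)OC[C@@]1(/C=C/C=C/[Si](C)(C)C)[C@@H](O)CCC(C)(C)[C@H]1C1OCCO1 | intermediate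
15 | C1 acetate, C20 acrylate | C=CC(=O)OC[C@@]1(/C=C/C=C/[Si](C)(C)C)[C@@H](OC(C)=O)CCC(C)(C)[C@H]1C1OCCO1 | intermediate
16 | C20 2-(1-hydroxyethyl)acrylate | CC(O)C(=C)C(=O)OC[C@@]1(/C=C/C=C/[Si](C)(C)C)[C@@H](OC(C)=O)CCC(C)(C)[C@H]1C1OCCO1 | intermediate
17 | C20 2-methylene-3-oxobutanoate | CC(=O)C(=C)C(=O)OC[C@@]1(/C=C/C=C/[Si](C)(C)C)[C@@H](OC(C)=O)CCC(C)(C)[C@H]1C1OCCO1 | intermediate
18 | Diels–Alder adduct (cis-fused lactone, C8 acetyl, C13 SiMe3, C11=C12) | C1=C[C@@H]2[C@@](C[C@H]1[Si](C)(C)C)(C(C)=O)C(=O)OC[C@]21[C@@H](OC(C)=O)CCC(C)(C)[C@H]1C1OCCO1 | intermediate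
19 | desilylated lactone, C12=C13 | C1[C@@H]2[C@@](CC=C1)(C(C)=O)C(=O)OC[C@]21[C@@H](OC(C)=O)CCC(C)(C)[C@H]1C1OCCO1 | intermediate
20 | C15 trimethylsilyl enol ether of 19 | C1[C@@H]2[C@@](CC=C1)(C(=C)O[Si](C)(C)C)C(=O)OC[C@]21[C@@H](OC(C)=O)CCC(C)(C)[C@H]1C1OCCO1 | intermediate
21 | tetracyclic 17-nor-15-ketone, C11=C12 | C1[C@@H]2C=C[C@@H]3[C@](C2)(C(=O)OC[C@]32[C@@H](OC(C)=O)CCC(C)(C)[C@H]2C2OCCO2)C1=O | intermediate
22 | saturated 17-nor-15-ketone | C1[C@@H]2CC[C@@H]3[C@](C2)(C(=O)OC[C@]32[C@@H](OC(C)=O)CCC(C)(C)[C@H]2C2OCCO2)C1=O | intermediate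
23 | 16-(dimethylaminomethyl) 15-ketone (C16 epimers) | CN(C)CC1[C@@H]2CC[C@@H]3[C@](C2)(C(=O)OC[C@]32[C@@H](OC(C)=O)CCC(C)(C)[C@H]2C2OCCO2)C1=O | intermediate
24 | methiodide of 23 | C[N+](C)(C)CC1[C@@H]2CC[C@@H]3[C@](C2)(C(=O)OC[C@]32[C@@H](OC(C)=O)CCC(C)(C)[C@H]2C2OCCO2)C1=O.[I-] | intermediate
25 | 15-oxo-16-methylene enone, dioxolane | C=C1[C@@H]2CC[C@@H]3[C@](C2)(C(=O)OC[C@]32[C@@H](OC(C)=O)CCC(C)(C)[C@H]2C2OCCO2)C1=O | intermediate
26 | C15 allylic alcohol, dioxolane | C=C1[C@@H]2CC[C@@H]3[C@](C2)(C(=O)OC[C@]32[C@@H](OC(C)=O)CCC(C)(C)[C@H]2C2OCCO2)[C@@H]1O | intermediate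
27 | CNP0117386.1 | C=C1[C@@H]2CC[C@@H]3[C@](C2)(C(=O)OC[C@]32[C@@H](OC(C)=O)CCC(C)(C)[C@H]2C=O)[C@@H]1O | target

**Step count:** 18 steps in total; longest linear sequence 17 steps (steps 1, 2 and 4–18; step 3 prepares the hydrazone reagent).

**Steps most likely to fail**

Step 12 (key step). The diene π-face or the endo/exo sense may not be discriminated, or the transient methylene keto ester may dimerise by hetero-Diels–Alder reaction faster than it cyclises. The fallback sets out from 16. Silylation (TBSCl, imidazole, DMF) gives the tert-butyldimethylsilyl ether F2, an isolable, singly activated triene. Thermal intramolecular Diels–Alder reaction (PhMe, 180 °C, BHT, sealed tube), in which only the tether carbonyl can be endo and the branched silyloxyethyl group stays exo, should give the silyloxyethyl adduct F3. HF·pyridine then frees the carbinol adduct F4, and Dess–Martin oxidation comes back to the route at 18.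

Step 4. The auxiliary may give low or reversed facial selectivity on this cyclic acceptor, or the hydrazone may add 1,2. The fallback sets out from 5. Catalytic Michael addition of nitromethane under a quinidine- or quinine-derived squaramide (hydrogen-bonding catalyst, whichever pseudoenantiomer leads to C5 as in the target; CH2Cl2, −20 °C) gives the nitromethyl keto ester F1. A reductive Nef reaction (NaOMe, MeOH; then aq. TiCl3, NH4OAc) converts it into the keto aldehyde, where the fallback comes back to the route at 9 (acetalised as in step 5).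

Step 14. The palladium enolate may add sluggishly to the 1,2-disubstituted ring alkene, and the enol silane may be lost by hydrolysis before it cyclises. The fallback sets out from 19 through the same enol silane 20. NBS (THF, −78 °C) gives the α-bromo ketone F5. Tin-hydride-mediated radical cyclisation (Bu3SnH, AIBN, PhH, 80 °C, slow addition), 5-exo attack of the α-keto radical on C13 and hydrogen transfer to C12, comes back to the route directly at 22.

Further compounds
F1 | step 4 | methyl 5,5-dimethyl-6-(nitromethyl)-2-oxocyclohexane-1-carboxylate | COC(=O)C1C(=O)CCC(C)(C)[C@H]1C[N+](=O)[O-]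
F2 | step 12 | tert-butyldimethylsilyl ether of 16 | CC(O[Si](C)(C)C(C)(C)C)C(=C)C(=O)OC[C@@]1(/C=C/C=C/[Si](C)(C)C)[C@@H](OC(C)=O)CCC(C)(C)[C@H]1C1OCCO1
F3 | step 12 | Diels–Alder adduct with 1-(tert-butyldimethylsilyloxy)ethyl on C8 | C1=C[C@@H]2[C@@](C[C@H]1[Si](C)(C)C)(C(C)O[Si](C)(C)C(C)(C)C)C(=O)OC[C@]21[C@@H](OC(C)=O)CCC(C)(C)[C@H]1C1OCCO1
F4 | step 12 | Diels–Alder adduct with 1-hydroxyethyl on C8 | C1=C[C@@H]2[C@@](C[C@H]1[Si](C)(C)C)(C(C)O)C(=O)OC[C@]21[C@@H](OC(C)=O)CCC(C)(C)[C@H]1C1OCCO1
F5 | step 14 | α-bromo ketone of 19 | C1[C@@H]2[C@@](CC=C1)(C(=O)CBr)C(=O)OC[C@]21[C@@H](OC(C)=O)CCC(C)(C)[C@H]1C1OCCO1
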